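Everything rests on cutting the terminal furan-2(5H)-one ring (O1, C2, C3, C4, C5) into three pieces: propargyl alcohol supplies O1–C5 and the C4≡C3 unit, CO2 supplies C2, and the C12 chain enters at C4. One operation – copper-catalysed, alkoxide-directed anti addition of the chain Grignard reagent, carboxylation of the alkenylmagnesium and acid-induced closure – forms chain–C4, C3–C2 and O1–C2, exploiting the cis relation of C2 and C5 across C3=C4 that the ring demands. The precursor is an E,E-C12 homoallylic bromide ending in a dioxolane-masked aldehyde, built from geraniol. The (S)-configured E-alkylidene lactone is attached last by a Wittig reaction of a chiral-pool lactone ylide.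

Key step: step 10

Remark: Grignard reagent 5 is assumed to be bought as its THF solution (it can also be made from 2-(bromomethyl)-1,3-dioxolane and magnesium), and lactone 20 is the commercial (S) enantiomer derived from L-glutamic acid.

Step 1
Reactants: 1 geraniol
Product: 2 tert-butyl{[(2E)-3,7-dimethylocta-2,6-dien-1-yl]oxy}diphenylsilane
Conditions: TBDPSCl, imidazole, CH2Cl2, 0 °C → rt
Reagents that add atoms: tert-butyl(chloro)diphenylsilane, CC(C)(C)[Si](Cl)(c1ccccc1)c1ccccc1
Why: Imidazole-promoted silylation of a primary allylic alcohol (silyl ether protection) should be clean and gives an ether that withstands SeO2, phosphorus-based bromination and the Grignard coupling.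

Step 2
Reactants: 2 tert-butyl{[(2E)-3,7-dimethylocta-2,6-dien-1-yl]oxy}diphenylsilane
Product: 3 (2E,6E)-8-[(tert-butyldiphenylsilyl)oxy]-2,6-dimethylocta-2,6-dien-1-ol
Conditions: SeO2 (cat.), t-BuOOH, salicylic acid (cat.), CH2Cl2, rt; stopped before full conversion
Reagents that add atoms: selenium dioxide, O=[Se]=O (catalytic oxygen carrier); tert-butyl hydroperoxide, CC(C)(C)OO (stoichiometric oxygen source)
Why: Catalytic SeO2 allylic oxidation (ene reaction then [2,3]-sigmatropic shift) attacks the more electron-rich terminal trisubstituted alkene at its E-methyl group, so the mechanism fixes the new E-allylic alcohol while the alkene next to the silyloxy group is left alone.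

Step 3
Reactants: 3 (2E,6E)-8-[(tert-butyldiphenylsilyl)oxy]-2,6-dimethylocta-2,6-dien-1-ol
Product: 4 {[(2E,6E)-8-bromo-3,7-dimethylocta-2,6-dien-1-yl]oxy}(tert-butyl)diphenylsilane
Conditions: CBr4, PPh3, CH2Cl2, 0 °C; used at once
Reagents that add atoms: carbon tetrabromide, BrC(Br)(Br)Br
Why: Appel bromination displaces the primary allylic oxyphosphonium ion by SN2 at low temperature, without allylic transposition or loss of E geometry.

Step 4
Reactants: 4 {[(2E,6E)-8-bromo-3,7-dimethylocta-2,6-dien-1-yl]oxy}(tert-butyl)diphenylsilane; 5 (1,3-dioxolan-2-ylmethyl)magnesium bromide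
Product: 6 tert-butyl{[(2E,6E)-9-(1,3-dioxolan-2-yl)-3,7-dimethylnona-2,6-dien-1-yl]oxy}diphenylsilane
Conditions: Li2CuCl4 (5 mol%), THF, −30 → 0 °C
Reagents that add atoms: none
Why: Copper-catalysed cross-coupling of a Grignard reagent with a primary allylic bromide in THF should occur at the α-carbon with retention of the E alkene, the cyclic acetal slowing β-elimination of the organomagnesium and the silyl ether being inert.

Step 5
Reactants: 6 tert-butyl{[(2E,6E)-9-(1,3-dioxolan-2-yl)-3,7-dimethylnona-2,6-dien-1-yl]oxy}diphenylsilane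
Product: 7 (2E,6E)-9-(1,3-dioxolan-2-yl)-3,7-dimethylnona-2,6-dien-1-ol
Conditions: TBAF, THF, rt
Reagents that add atoms: none
Why: Fluoride-induced desilylation, driven by the strong Si–F bond, runs under basic conditions that leave the dioxolane untouched.

Step 6
Reactants: 7 (2E,6E)-9-(1,3-dioxolan-2-yl)-3,7-dimethylnona-2,6-dien-1-ol
Product: 8 (2E,6E)-9-(1,3-dioxolan-2-yl)-3,7-dimethylnona-2,6-dienal
Conditions: activated MnO2, CH2Cl2, rt
Reagents that add atoms: none
Why: Activated MnO2 oxidises allylic alcohols selectively under neutral conditions, so the enal should form without E/Z isomerisation or acetal loss.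

Step 7
Reactants: 8 (2E,6E)-9-(1,3-dioxolan-2-yl)-3,7-dimethylnona-2,6-dienal
Product: 9 2-[(3E,7E)-3,7-dimethyldeca-3,7,9-trien-1-yl]-1,3-dioxolane
Conditions: Ph3PCH3Br, KOt-Bu (slight deficit), THF, 0 °C → rt
Reagents that add atoms: methyltriphenylphosphonium bromide, C[P+](c1ccccc1)(c1ccccc1)c1ccccc1.[Br-]
Why: Wittig methylenation with the non-stabilised ylide is fast on an enal and creates only a terminal CH2, so no new geometry arises and the existing E alkene is kept.

Step 8
Reactants: 9 2-[(3E,7E)-3,7-dimethyldeca-3,7,9-trien-1-yl]-1,3-dioxolane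
Product: 11 (3E,7E)-10-(1,3-dioxolan-2-yl)-4,8-dimethyldeca-3,7-dien-1-ol, via B-alkyl-9-BBN adduct 10 (not isolated)
Conditions: 9-BBN, THF, 0 °C → rt; then NaOH, H2O2, 0 °C → rt
Reagents that add atoms: hydrogen peroxide, OO
Why: 9-BBN hydroborates the monosubstituted terminal alkene anti-Markovnikov far faster than any trisubstituted alkene, and alkaline peroxide oxidation (to which the acetal is stable) then gives the primary homoallylic alcohol.

Step 9
Reactants: 11 (3E,7E)-10-(1,3-dioxolan-2-yl)-4,8-dimethyldeca-3,7-dien-1-ol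
Product: 12 2-[(3E,7E)-10-bromo-3,7-dimethyldeca-3,7-dien-1-yl]-1,3-dioxolane
Conditions: CBr4, PPh3, imidazole (cat.), CH2Cl2, 0 °C
Reagents that add atoms: carbon tetrabromide, BrC(Br)(Br)Br
Why: Appel bromination by SN2 on the primary oxyphosphonium ion, buffered by imidazole, keeps the medium non-acidic so that the dioxolane and both E alkenes survive.

Step 10
Reactants: 12 2-[(3E,7E)-10-bromo-3,7-dimethyldeca-3,7-dien-1-yl]-1,3-dioxolane; 13 propargyl alcohol; 14 carbon dioxide
Product: 18 4-[(3E,7E)-10-(1,3-dioxolan-2-yl)-4,8-dimethyldeca-3,7-dien-1-yl]furan-2(5H)-one, via chain Grignard reagent 15 (not isolated), via alkenylmagnesium chelate 16 (not isolated), via Z-hydroxy acid 17 (not isolated)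
Conditions: 12, Mg, THF, 35 °C; separately 13, i-PrMgCl (1 equiv. per 13), THF, −30 °C; CuI (10 mol%), then 15, −20 °C → rt; CO2 (g), −40 °C → rt; 1 M HCl to pH 3, 0 °C
Reagents that add atoms: none
Why: Transmetalation of 15 to copper gives an organocopper that adds across the alkyne of the chloromagnesium propargyl alkoxide, delivering the chain to the internal carbon (future C4) and the metal to the terminal carbon (future C3); binding to the alkoxide oxygen holds the carbon–metal bond cis to the CH2O arm, hence anti to the entering chain, and return to magnesium gives the five-membered oxamagnesacycle 16. Alkenyl Grignard reagents are carboxylated with retention, so CO2 joins C2 to C3 cis to C5, and on acidification hydroxy acid 17 closes by 5-exo-trig acyl substitution (O1 attacks C2, water leaves). The closest known reaction type is the copper(I)-catalysed anti-carbomagnesiation of propargylic alcohols with electrophilic trapping of the alkenylmagnesium by iodine or CO2, which is established for primary alkyl Grignard reagents. No stereocentre is formed; the selectivities needed are chain delivery to the internal carbon and anti addition, and both are secured by the magnesium alkoxide chelate, since only the cis acid–alcohol pair can lactonise. Neutralising the hydroxyl beforehand with i-PrMgCl keeps the chain reagent from being spent as a base, the dioxolane and the isolated alkenes are inert to the organometallics, and acidification is held at pH 3 and 0 °C to preserve the acetal.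

Step 11
Reactants: 18 4-[(3E,7E)-10-(1,3-dioxolan-2-yl)-4,8-dimethyldeca-3,7-dien-1-yl]furan-2(5H)-one
Product: 19 (4E,8E)-4,8-dimethyl-11-(5-oxo-2,5-dihydrofuran-3-yl)undeca-4,8-dienal
Conditions: 1 M HCl, THF, rt
Reagents that add atoms: water, O
Why: Acid-catalysed acetal hydrolysis releases the aldehyde, while the butenolide and the isolated trisubstituted alkenes tolerate dilute acid at room temperature.

Step 12
Reactants: 20 (S)-5-(hydroxymethyl)dihydrofuran-2(3H)-one
Product: 21 (S)-5-oxotetrahydrofuran-2-carbaldehyde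
Conditions: (COCl)2, DMSO, CH2Cl2, −78 °C; Et3N, −78 → −20 °C; used crude
Reagents that add atoms: none
Why: Swern oxidation stops at the aldehyde under cold, non-aqueous conditions that should not epimerise the adjacent stereocentre, which comes unchanged from the chiral pool.

Step 13
Reactants: 21 (S)-5-oxotetrahydrofuran-2-carbaldehyde
Product: 22 (S)-5-(2-methylprop-1-en-1-yl)dihydrofuran-2(3H)-one
Conditions: i-PrPPh3I, KHMDS, THF, 0 °C; then 21, −78 → 0 °C
Reagents that add atoms: isopropyltriphenylphosphonium iodide, CC(C)[P+](c1ccccc1)(c1ccccc1)c1ccccc1.[I-]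
Why: Wittig olefination with the non-stabilised isopropylidene ylide at −78 °C is much faster at the aldehyde than at the lactone carbonyl, raises no E/Z question because the new alkene carbon carries two methyl groups, and leaves the C5 (S) centre as it was.

Step 14
Reactants: 22 (S)-5-(2-methylprop-1-en-1-yl)dihydrofuran-2(3H)-one
Product: 24 (5S)-3-bromo-5-(2-methylprop-1-en-1-yl)dihydrofuran-2(3H)-one (C3 epimers), via silyl ketene acetal 23 (not isolated)
Conditions: LDA, THF, −78 °C; TMSCl; NBS, −78 °C
Reagents that add atoms: N-bromosuccinimide, O=C1CCC(=O)N1Br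
Why: Kinetic enolisation, O-silylation and electrophilic bromination of the silyl ketene acetal, which is far more nucleophilic than the trisubstituted alkene, gives the α-bromolactone, whose C3 configuration is irrelevant because C3 later becomes sp2.

Step 15
Reactants: 24 (5S)-3-bromo-5-(2-methylprop-1-en-1-yl)dihydrofuran-2(3H)-one
Product: 25 [(5S)-5-(2-methylprop-1-en-1-yl)-2-oxotetrahydrofuran-3-yl]triphenylphosphonium bromide
Conditions: PPh3, toluene, 70 °C
Reagents that add atoms: triphenylphosphine, c1ccc(cc1)P(c1ccccc1)c1ccccc1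
Why: SN2 quaternisation of triphenylphosphine by an α-bromolactone is the standard entry to lactone Wittig salts, and the neutral medium avoids ionisation of the allylic C5–O bond.

Step 16
Reactants: 19 (4E,8E)-4,8-dimethyl-11-(5-oxo-2,5-dihydrofuran-3-yl)undeca-4,8-dienal; 25 [(5S)-5-(2-methylprop-1-en-1-yl)-2-oxotetrahydrofuran-3-yl]triphenylphosphonium bromide
Product: 27 (3E,5S)-3-[(4E,8E)-4,8-dimethyl-11-(5-oxo-2,5-dihydrofuran-3-yl)undeca-4,8-dien-1-ylidene]-5-(2-methylprop-1-en-1-yl)dihydrofuran-2(3H)-one (CNP0237694.1), via lactone ylide 26 (not isolated)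
Conditions: 25, Et3N, CH2Cl2, rt; then 19, rt → 40 °C
Reagents that add atoms: none
Why: Triethylamine deprotonates the ester-stabilised phosphonium salt to a stabilised ylide whose Wittig reaction with an aliphatic aldehyde is thermodynamically controlled and should give the E-alkylidene lactone (chain trans to C=O) under near-neutral conditions that spare the butenolide, the allylic lactone C–O bond and the (S) centre.

Compound list
1 | geraniol | CC(C)=CCC/C(C)=C/CO | starting material
2 | tert-butyl{[(2E)-3,7-dimethylocta-2,6-dien-1-yl]oxy}diphenylsilane | CC(C)=CCC/C(C)=C/CO[Si](c1ccccc1)(c1ccccc1)C(C)(C)C | intermediate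
3 | (2E,6E)-8-[(tert-butyldiphenylsilyl)oxy]-2,6-dimethylocta-2,6-dien-1-ol | OC/C(C)=C/CC/C(C)=C/CO[Si](c1ccccc1)(c1ccccc1)C(C)(C)C | intermediate
4 | {[(2E,6E)-8-bromo-3,7-dimethylocta-2,6-dien-1-yl]oxy}(tert-butyl)diphenylsilane | BrC/C(C)=C/CC/C(C)=C/CO[Si](c1ccccc1)(c1ccccc1)C(C)(C)C | intermediate
5 | (1,3-dioxolan-2-ylmethyl)magnesium bromide | Br[Mg]CC1OCCO1 | starting material
6 | tert-butyl{[(2E,6E)-9-(1,3-dioxolan-2-yl)-3,7-dimethylnona-2,6-dien-1-yl]oxy}diphenylsilane | CC(C)(C)[Si](OC/C=C(C)/CC/C=C(C)/CCC1OCCO1)(c1ccccc1)c1ccccc1 | intermediate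
7 | (2E,6E)-9-(1,3-dioxolan-2-yl)-3,7-dimethylnona-2,6-dien-1-ol | OC/C=C(C)/CC/C=C(C)/CCC1OCCO1 | intermediate
8 | (2E,6E)-9-(1,3-dioxolan-2-yl)-3,7-dimethylnona-2,6-dienal | O=C/C=C(C)/CC/C=C(C)/CCC1OCCO1 | intermediate
9 | 2-[(3E,7E)-3,7-dimethyldeca-3,7,9-trien-1-yl]-1,3-dioxolane | C=C/C=C(C)/CC/C=C(C)/CCC1OCCO1 | intermediate
10 | 9-[(3E,7E)-10-(1,3-dioxolan-2-yl)-4,8-dimethyldeca-3,7-dien-1-yl]-9-borabicyclo[3.3.1]nonane | B1(CC/C=C(C)/CC/C=C(C)/CCC3OCCO3)C2CCCC1CCC2 | intermediate (not isolated)
11 | (3E,7E)-10-(1,3-dioxolan-2-yl)-4,8-dimethyldeca-3,7-dien-1-ol | OCC/C=C(C)/CC/C=C(C)/CCC1OCCO1 | intermediate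
12 | 2-[(3E,7E)-10-bromo-3,7-dimethyldeca-3,7-dien-1-yl]-1,3-dioxolane | BrCC/C=C(C)/CC/C=C(C)/CCC1OCCO1 | intermediate
13 | propargyl alcohol | C#CCO | starting material
14 | carbon dioxide | O=C=O | starting material
15 | [(3E,7E)-10-(1,3-dioxolan-2-yl)-4,8-dimethyldeca-3,7-dien-1-yl]magnesium bromide | Br[Mg]CC/C=C(C)/CC/C=C(C)/CCC1OCCO1 | intermediate (not isolated)
16 | 4-[(3E,7E)-10-(1,3-dioxolan-2-yl)-4,8-dimethyldeca-3,7-dien-1-yl]-2,5-dihydro-1,2-oxamagnesole (magnesium on the former terminal alkyne carbon, cis to CH2O) | O1[Mg]C=C(CC/C=C(C)/CC/C=C(C)/CCC2OCCO2)C1 | intermediate (not isolated)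
17 | (2Z,6E,10E)-13-(1,3-dioxolan-2-yl)-3-(hydroxymethyl)-7,11-dimethyltrideca-2,6,10-trienoic acid | OC(=O)/C=C(\CO)CC/C=C(C)/CC/C=C(C)/CCC1OCCO1 | intermediate (not isolated)
18 | 4-[(3E,7E)-10-(1,3-dioxolan-2-yl)-4,8-dimethyldeca-3,7-dien-1-yl]furan-2(5H)-one | O=C1C=C(CC/C=C(C)/CC/C=C(C)/CCC2OCCO2)CO1 | intermediate
19 | (4E,8E)-4,8-dimethyl-11-(5-oxo-2,5-dihydrofuran-3-yl)undeca-4,8-dienal | O=CCC/C(C)=C/CC/C(C)=C/CCC1=CC(=O)OC1 | intermediate
20 | (S)-5-(hydroxymethyl)dihydrofuran-2(3H)-one | OC[C@@H]1CCC(=O)O1 | starting material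
21 | (S)-5-oxotetrahydrofuran-2-carbaldehyde | O=C[C@@H]1CCC(=O)O1 | intermediate
22 | (S)-5-(2-methylprop-1-en-1-yl)dihydrofuran-2(3H)-one | CC(C)=C[C@@H]1CCC(=O)O1 | intermediate
23 | trimethyl{[(5S)-5-(2-methylprop-1-en-1-yl)-4,5-dihydrofuran-2-yl]oxy}silane | CC(C)=C[C@@H]1CC=C(O[Si](C)(C)C)O1 | intermediate (not isolated)
24 | (5S)-3-bromo-5-(2-methylprop-1-en-1-yl)dihydrofuran-2(3H)-one, C3 epimers | CC(C)=C[C@@H]1CC(Br)C(=O)O1 | intermediate
25 | [(5S)-5-(2-methylprop-1-en-1-yl)-2-oxotetrahydrofuran-3-yl]triphenylphosphonium bromide | CC(C)=C[C@@H]1CC([P+](c2ccccc2)(c2ccccc2)c2ccccc2)C(=O)O1.[Br-] | intermediate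
26 | (S)-5-(2-methylprop-1-en-1-yl)-3-(triphenyl-λ5-phosphanylidene)dihydrofuran-2(3H)-one | CC(C)=C[C@@H]1CC(=P(c2ccccc2)(c2ccccc2)c2ccccc2)C(=O)O1 | intermediate (not isolated)
27 | (3E,5S)-3-[(4E,8E)-4,8-dimethyl-11-(5-oxo-2,5-dihydrofuran-3-yl)undeca-4,8-dien-1-ylidene]-5-(2-methylprop-1-en-1-yl)dihydrofuran-2(3H)-one | CC(C)=C[C@@H]1C/C(=C\CC/C(C)=C/CC/C(C)=C/CCC2=CC(=O)OC2)C(=O)O1 | target

Total step count: 16. Longest linear sequence: 12 (steps 1–11 and 16); steps 12–15 form the side branch to salt 25.

Steps most likely to fail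

Step 10. The chain Grignard reagent may be lost by protonolysis at the acetylenic C–H or by Wurtz coupling during magnesium insertion. The carbometalation may also stall, or the alkenylmagnesium may be protonated before CO2 arrives, which would give the uncarboxylated allylic alcohol. The fallback leaves the organomagnesium chemistry altogether and sets out from triene 9. Hydroboration with 9-BBN as in step 8 gives borane 10, which is not oxidised. It is instead coupled in the same flask with commercial 4-bromofuran-2(5H)-one by a B-alkyl Suzuki–Miyaura reaction (Pd(dppf)Cl2, AsPh3, Cs2CO3, DMF/THF/H2O, rt). This joins the chain to C4 of a preformed butenolide and returns to the route at 18. The detour makes no compound outside the list (F0).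

Step 4. The β-dioxygenated Grignard reagent may undergo β-elimination or transmetalate sluggishly, so that SN2' attack or homocoupling of the allylic bromide takes over. The fallback sets out from bromide 4 and uses enolate-type alkylation. Lithiated acetaldehyde N-cyclohexylimine (LDA, THF, −78 °C) should give (4E,8E)-10-[(tert-butyldiphenylsilyl)oxy]-N-cyclohexyl-4,8-dimethyldeca-4,8-dien-1-imine F1. Work-up with aqueous oxalic acid hydrolyses it to (4E,8E)-10-[(tert-butyldiphenylsilyl)oxy]-4,8-dimethyldeca-4,8-dienal F2. Acetalisation with ethylene glycol and PPTS in refluxing benzene with water removal then returns to the route at 6.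

Step 15 (together with step 14). Triphenylphosphine may attack bromine instead of carbon, causing reductive debromination. HBr may also be eliminated, or the allylic C5–O bond may ionise on prolonged heating. The fallback sets out from lactone 22 and makes the C–P bond by rearrangement, not by substitution. Treatment with LDA (2.2 equiv.) and diethyl chlorophosphate in THF from −78 °C to rt (vinyl phosphate to phosphonate 1,3-shift) should give diethyl [(5S)-5-(2-methylprop-1-en-1-yl)-2-oxotetrahydrofuran-3-yl]phosphonate F3. A Horner–Wadsworth–Emmons reaction of F3 with aldehyde 19 (LiCl, i-Pr2NEt, MeCN, rt) returns to the route at 27. The E isomer is expected to predominate, and any Z isomer would be removed by chromatography.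

Further compounds
F0 | step 10 | none | none
F1 | step 4 | (4E,8E)-10-[(tert-butyldiphenylsilyl)oxy]-N-cyclohexyl-4,8-dimethyldeca-4,8-dien-1-imine | CC(C)(C)[Si](OC/C=C(C)/CC/C=C(C)/CCC=NC1CCCCC1)(c1ccccc1)c1ccccc1
F2 | step 4 | (4E,8E)-10-[(tert-butyldiphenylsilyl)oxy]-4,8-dimethyldeca-4,8-dienal | CC(C)(C)[Si](OC/C=C(C)/CC/C=C(C)/CCC=O)(c1ccccc1)c1ccccc1
F3 | step 15 | diethyl [(5S)-5-(2-methylprop-1-en-1-yl)-2-oxotetrahydrofuran-3-yl]phosphonate | CC(C)=C[C@@H]1CC(P(=O)(OCC)OCC)C(=O)O1
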